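## Retrosynthetic overview

1. Target 14 ⇒ diphenol 12 by removing the C6 prenyl group (C-alkylation at the only unsubstituted ring carbon); 12 ⇒ bis-benzyl ether 11.
2. 11 ⇒ aldehyde 10 by cutting C3–C4 of the pyranone ring. The feature used: C3, its methyl and the C3–C4 bond of the 2,3-dimethylchroman-4-one are the vinyl group of an aryl (S)-but-3-en-2-yl ether lying ortho to a formyl group, and the ether carbinol carbon is C2 with its methyl and configuration already set.
3. 10 ⇒ salicylaldehyde 8 + (R)-but-3-en-2-ol (Mitsunobu, inversion); 8 ⇒ phenol 7 (phenol-directed ortho-formylation at its single free ortho carbon).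
4. 7 ⇒ dihydrocoumarin 6 (lactone methanolysis) ⇒ coumarin 5 (asymmetric CuH conjugate reduction sets the hexanoate stereocentre) ⇒ phloroglucinol + ethyl 3-oxohexanoate (Pechmann).
5. Ring order: coumarin lactone first (step 1, opened again in step 4); chromanone pyranone ring last (step 7).

Key step: step 7

Assumption: in step 3 the ligand is written as (R)-DTBM-SEGPHOS; the sense of induction for this 4-alkylcoumarin should be confirmed on a test scale and the (S)-ligand used instead if needed, with no other change.
Chromanone numbering used throughout: O1, C2, C3, C4 (C=O), C4a, C5–C8, C8a.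

## Route

Step 1
Reactants: 1 phloroglucinol; 2 ethyl 3-oxohexanoate
Product: 3 5,7-dihydroxy-4-propylcoumarin (5,7-dihydroxy-4-propyl-2H-chromen-2-one)
Conditions: CF3SO3H, 0 °C → rt
Reagents that add atoms: none
Why: Pechmann condensation of a keto ester with a highly activated phenol (ring hydroxyalkylation, dehydration and lactonisation); the threefold symmetry of phloroglucinol leaves no regiochemical choice.

Step 2
Reactants: 3 5,7-dihydroxy-4-propylcoumarin; 4 benzyl bromide
Product: 5 5,7-bis(benzyloxy)-4-propylcoumarin
Conditions: BnBr (2.4 equiv in all), K2CO3, DMF, 60 °C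
Reagents that add atoms: benzyl bromide (second equivalent), BrCc1ccccc1
Why: Twofold Williamson etherification, one equivalent of benzyl bromide being consumed at each of the two acidic coumarin phenols under anhydrous carbonate, which leaves the lactone closed and removes every free OH before the hydride step.

Step 3
Reactants: 5 5,7-bis(benzyloxy)-4-propylcoumarin
Product: 6 (4S)-5,7-bis(benzyloxy)-4-propylchroman-2-one
Conditions: Cu(OAc)2·H2O (cat.), (R)-DTBM-SEGPHOS (cat.), (EtO)2MeSiH, t-BuOH, toluene, rt
Reagents that add atoms: none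
Why: Asymmetric CuH-catalysed conjugate reduction of a 4-substituted coumarin; the ligated CuH delivers hydride to one face of C4, distinguishing the fused arene from the propyl chain and so setting the (4S) centre, and t-BuOH protonates the copper enolate before it can over-reduce or ring-open.

Step 4
Reactants: 6 (4S)-5,7-bis(benzyloxy)-4-propylchroman-2-one
Product: 7 methyl (3S)-3-[2,4-bis(benzyloxy)-6-hydroxyphenyl]hexanoate
Conditions: NaOMe (1.2 equiv), MeOH/THF, 0 °C → rt; then AcOH (1.2 equiv), 0 °C, extractive work-up without heating; used crude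
Reagents that add atoms: sodium methoxide, C[O-].[Na+]
Why: Base-mediated transesterification of the reactive aryl lactone, driven by formation of the weakly basic phenoxide; the benzylic stereocentre is beta to the carbonyl and not acidic, and cold neutral work-up limits relactonisation.

Step 5
Reactants: 7 methyl (3S)-3-[2,4-bis(benzyloxy)-6-hydroxyphenyl]hexanoate
Product: 8 methyl (3S)-3-[4,6-bis(benzyloxy)-3-formyl-2-hydroxyphenyl]hexanoate
Conditions: MgCl2, Et3N, (CH2O)n, MeCN, reflux; cold dilute HCl work-up
Reagents that add atoms: paraformaldehyde (as formaldehyde), C=O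
Why: Magnesium-mediated ortho-formylation (Casnati–Skattebøl type): the magnesium phenoxide delivers formaldehyde to its one free ortho carbon and a second formaldehyde oxidises the benzylic alkoxide by hydride transfer, so the carbon between the two benzyl ethers is left alone.

Step 6
Reactants: 8 methyl (3S)-3-[4,6-bis(benzyloxy)-3-formyl-2-hydroxyphenyl]hexanoate; 9 (R)-but-3-en-2-ol
Product: 10 methyl (3S)-3-[4,6-bis(benzyloxy)-2-[(2S)-but-3-en-2-yloxy]-3-formylphenyl]hexanoate
Conditions: PPh3, DIAD, toluene, 0 °C → rt
Reagents that add atoms: none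
Why: Mitsunobu etherification: the acidic, chelated salicylaldehyde OH displaces the alkoxyphosphonium derived from 9 by SN2 with inversion, so the (R)-alcohol gives the (S)-ether that carries the future C2.

Step 7
Reactants: 10 methyl (3S)-3-[4,6-bis(benzyloxy)-2-[(2S)-but-3-en-2-yloxy]-3-formylphenyl]hexanoate
Product: 11 methyl (3S)-3-[(2S,3S)-5,7-bis(benzyloxy)-2,3-dimethyl-4-oxochroman-8-yl]hexanoate
Conditions: 3-mesityl-5,6,7,8-tetrahydro-4H-cyclohepta[d]thiazol-3-ium perchlorate (20 mol %), DBU (40 mol %), 1,4-dioxane, 120 °C, sealed tube, argon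
Reagents that add atoms: none
Why: DBU releases the thiazol-2-ylidene, which adds to the formyl carbon of 10 and after proton transfer gives the Breslow intermediate; its nucleophilic carbon and enol O–H add across the pendant vinyl group in a concerted, asynchronous five-centre transition state, the acyl carbon bonding to the internal alkene carbon and the hydrogen passing to the terminal carbon, and loss of the carbene then gives the ketone. The closest known reaction is the carbene-catalysed intramolecular hydroacylation of unactivated alkenes in 2-allyloxybenzaldehydes to 3-methylchroman-4-ones; the present aldehyde differs in being flanked by two oxygens and in carrying a methyl group on the ether carbon. The pyranone ring closes in the 6-exo-trig mode, forming C3–C4 and the C–H bond of the C3 methyl. C3 is the one new stereocentre: with the C2 methyl pseudo-equatorial in the half-chair transition state the developing C3 methyl lies trans to it, and because C3 is alpha to the new ketone the DBU present can equilibrate any cis material to the more stable trans (2S,3S) arrangement, C2 taking no part in the bond changes. The step needs acyl transfer to the internal carbon and reaction with the alkene in preference to aldehyde–aldehyde coupling; the three-atom O–CH(CH3)–CH= tether allows only the six-membered closure and the two ortho substituents of the aldehyde disfavour benzoin-type dimerisation, while the ester, benzyl ethers and side-chain stereocentre are spectators.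

Step 8
Reactants: 11 methyl (3S)-3-[(2S,3S)-5,7-bis(benzyloxy)-2,3-dimethyl-4-oxochroman-8-yl]hexanoate
Product: 12 methyl (3S)-3-[(2S,3S)-5,7-dihydroxy-2,3-dimethyl-4-oxochroman-8-yl]hexanoate
Conditions: H2 (1 atm), Pd/C, EtOAc, rt
Reagents that add atoms: none
Why: Catalytic hydrogenolysis of aryl benzyl ethers under neutral conditions, which leave the electron-rich aryl ketone, the methyl ester and all three stereocentres untouched.

Step 9
Reactants: 12 methyl (3S)-3-[(2S,3S)-5,7-dihydroxy-2,3-dimethyl-4-oxochroman-8-yl]hexanoate; 13 prenyl bromide (1-bromo-3-methylbut-2-ene)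
Product: 14 methyl (3S)-3-[(2S,3S)-5,7-dihydroxy-2,3-dimethyl-6-(3-methylbut-2-en-1-yl)-4-oxochroman-8-yl]hexanoate (target)
Conditions: NaOMe (1.05 equiv), MeOH, 0 °C → rt; AcOH quench at 0 °C
Reagents that add atoms: none
Why: Base-mediated C-prenylation of an acylphloroglucinol-type phenoxide in a protic solvent, which hydrogen-bonds the phenoxide oxygen and directs the allylic bromide to C6, the only unsubstituted ring carbon, flanked by both hydroxyls; methoxide in methanol cannot alter the methyl ester and keeps the hydroxy ester open.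

## Compound list

1 | phloroglucinol | Oc1cc(O)cc(O)c1 | starting material
2 | ethyl 3-oxohexanoate | CCCC(=O)CC(=O)OCC | starting material
3 | 5,7-dihydroxy-4-propylcoumarin | CCCC1=CC(=O)Oc2cc(O)cc(O)c12 | intermediate
4 | benzyl bromide | BrCc1ccccc1 | starting material
5 | 5,7-bis(benzyloxy)-4-propylcoumarin | CCCC1=CC(=O)Oc2cc(OCc3ccccc3)cc(OCc3ccccc3)c12 | intermediate
6 | (4S)-5,7-bis(benzyloxy)-4-propylchroman-2-one | CCC[C@H]1CC(=O)Oc2cc(OCc3ccccc3)cc(OCc3ccccc3)c12 | intermediate
7 | methyl (3S)-3-[2,4-bis(benzyloxy)-6-hydroxyphenyl]hexanoate | CCC[C@@H](CC(=O)OC)c1c(O)cc(OCc2ccccc2)cc1OCc1ccccc1 | intermediate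
8 | methyl (3S)-3-[4,6-bis(benzyloxy)-3-formyl-2-hydroxyphenyl]hexanoate | CCC[C@@H](CC(=O)OC)c1c(O)c(C=O)c(OCc2ccccc2)cc1OCc1ccccc1 | intermediate
9 | (R)-but-3-en-2-ol | C[C@@H](O)C=C | starting material
10 | methyl (3S)-3-[4,6-bis(benzyloxy)-2-[(2S)-but-3-en-2-yloxy]-3-formylphenyl]hexanoate | CCC[C@@H](CC(=O)OC)c1c(OCc2ccccc2)cc(OCc2ccccc2)c(C=O)c1O[C@@H](C)C=C | intermediate
11 | methyl (3S)-3-[(2S,3S)-5,7-bis(benzyloxy)-2,3-dimethyl-4-oxochroman-8-yl]hexanoate | CCC[C@@H](CC(=O)OC)c1c(OCc2ccccc2)cc(OCc2ccccc2)c2c1O[C@@H](C)[C@H](C)C2=O | intermediate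
12 | methyl (3S)-3-[(2S,3S)-5,7-dihydroxy-2,3-dimethyl-4-oxochroman-8-yl]hexanoate | CCC[C@@H](CC(=O)OC)c1c(O)cc(O)c2c1O[C@@H](C)[C@H](C)C2=O | intermediate
13 | prenyl bromide (1-bromo-3-methylbut-2-ene) | CC(C)=CCBr | starting material
14 | methyl (3S)-3-[(2S,3S)-5,7-dihydroxy-2,3-dimethyl-6-(3-methylbut-2-en-1-yl)-4-oxochroman-8-yl]hexanoate | CCC[C@@H](CC(=O)OC)c1c(O)c(CC=C(C)C)c(O)c2c1O[C@@H](C)[C@H](C)C2=O | target

## Step count

Total step count: 9. Longest linear sequence: 9 steps (1 → 14).

## Steps most likely to fail

**Step 7 (carbene hydroacylation).** Carbene addition to a formyl group crowded by two ortho oxygens may be slow or incomplete. At 120 °C the butenyl group may migrate thermally (Claisen-type shift to the free ring carbon). Base may also open the product ring through the C3 enolate (retro-oxa-Michael), which would erode C2.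
Fallback, from 10, returning at 11: an acyl-radical closure of the same C3–C4 bond. The aldehyde is oxidised (NaClO2, NaH2PO4, 2-methylbut-2-ene, t-BuOH/H2O, rt) to 4,6-bis(benzyloxy)-2-[(2S)-but-3-en-2-yloxy]-3-[(3S)-1-methoxy-1-oxohexan-3-yl]benzoic acid F1. This is converted with PhSeSePh and PBu3 (CH2Cl2, rt) into Se-phenyl 4,6-bis(benzyloxy)-2-[(2S)-but-3-en-2-yloxy]-3-[(3S)-1-methoxy-1-oxohexan-3-yl]benzenecarboselenoate F2. Bu3SnH and AIBN in benzene at 80 °C then generate the aroyl radical, which closes 6-exo-trig onto the vinyl group; the primary radical takes hydrogen from the stannane. The resulting C3 mixture is equilibrated with catalytic DBU in CH2Cl2 at rt to the trans chromanone 11.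

**Step 9 (C-prenylation).** O-alkylation may compete with C-alkylation, a second alkylation at C6 may destroy aromaticity, and the 7-OH may lactonise onto the ester during work-up.
Fallback, from 12, returning at 14: a regiospecific ether-then-rearrangement sequence. The non-chelated 7-OH is etherified with 3-chloro-3-methylbut-1-yne, DBU and catalytic CuCl2 in MeCN at 0 °C to give methyl (3S)-3-[(2S,3S)-5-hydroxy-2,3-dimethyl-7-[(2-methylbut-3-yn-2-yl)oxy]-4-oxochroman-8-yl]hexanoate F3. Semihydrogenation (H2, Pd/CaCO3 poisoned with Pb(OAc)2, quinoline, EtOAc) gives methyl (3S)-3-[(2S,3S)-5-hydroxy-2,3-dimethyl-7-[(2-methylbut-3-en-2-yl)oxy]-4-oxochroman-8-yl]hexanoate F4. Warming in toluene (80–110 °C) brings about an aromatic Claisen rearrangement; with C8 blocked, the allyl unit can only go to C6 with allylic transposition, which is the prenyl group of 14.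

**Step 6 (Mitsunobu etherification).** Displacement may be sluggish at a phenol that is both chelated and flanked by two substituents, and SN2' attack or ionisation of the allylic alkoxyphosphonium may erode regio- and enantiopurity.
Fallback, from 8, returning directly at 10 (no new compound, F0): palladium-catalysed asymmetric allylic etherification. Phenol 8 is treated with (E)-but-2-en-1-yl methyl carbonate, Pd2(dba)3·CHCl3 and the antipode of N,N'-(cyclohexane-1,2-diyl)bis[2-(diphenylphosphanyl)benzamide] that gives the (S)-branched ether, in CH2Cl2 at rt. The phenol attacks the π-crotylpalladium complex at its substituted terminus, so the configuration of the future C2 is set by the catalyst instead of by inversion of 9.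

## Further compounds

F1 | step 7 | 4,6-bis(benzyloxy)-2-[(2S)-but-3-en-2-yloxy]-3-[(3S)-1-methoxy-1-oxohexan-3-yl]benzoic acid | CCC[C@@H](CC(=O)OC)c1c(OCc2ccccc2)cc(OCc2ccccc2)c(C(=O)O)c1O[C@@H](C)C=C
F2 | step 7 | Se-phenyl 4,6-bis(benzyloxy)-2-[(2S)-but-3-en-2-yloxy]-3-[(3S)-1-methoxy-1-oxohexan-3-yl]benzenecarboselenoate | CCC[C@@H](CC(=O)OC)c1c(OCc2ccccc2)cc(OCc2ccccc2)c(C(=O)[Se]c2ccccc2)c1O[C@@H](C)C=C
F3 | step 9 | methyl (3S)-3-[(2S,3S)-5-hydroxy-2,3-dimethyl-7-[(2-methylbut-3-yn-2-yl)oxy]-4-oxochroman-8-yl]hexanoate | CCC[C@@H](CC(=O)OC)c1c(OC(C)(C)C#C)cc(O)c2c1O[C@@H](C)[C@H](C)C2=O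
F4 | step 9 | methyl (3S)-3-[(2S,3S)-5-hydroxy-2,3-dimethyl-7-[(2-methylbut-3-en-2-yl)oxy]-4-oxochroman-8-yl]hexanoate | CCC[C@@H](CC(=O)OC)c1c(OC(C)(C)C=C)cc(O)c2c1O[C@@H](C)[C@H](C)C2=O
F0 | step 6 | none | none
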